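**Retrosynthetic overview**

1. Target ⇐ LiAlH4 opening of a cis-fused 3,6-diaryl-furo[3,4-c]furan-1-one. The feature used is that the exocyclic CH2OH carbon on C3 and the ArCH(OH) carbon on C4 of the oxolane ring are cis on adjacent ring carbons. Joined through one oxygen they form a γ-lactone, which is the two carbons of an arylketene plus one inserted oxygen.
2. Lactone ⇐ Baeyer–Villiger oxygen insertion on the benzylic side of a cis-fused 2,6-diaryl-3-oxabicyclo[3.2.0]heptan-7-one.
3. Cyclobutanone ⇐ EtAlCl2-promoted (2+2) cycloaddition of an arylketene across C3=C4 of an (S)-2-aryl-2,5-dihydrofuran, anti to the C2 aryl, forming C3–C(=O) and C4–CH(Ar).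
4. Dihydrofuran ⇐ ring-closing metathesis of an allyl 1-arylallyl ether ⇐ lipase-resolved vinyl carbinol from O-pivaloylvanillin; ketene ⇐ O-pivaloylhomovanillic acid chloride.
5. Ring order: oxolane ring (metathesis), then the cyclobutanone (cycloaddition), expanded to the lactone ring, which is opened at the end.

Key step: step 8

**Remarks on the chemistry**

- Both phenols are carried as pivalates, not silyl ethers. An acyloxy para-substituent withholds the electron release that would let EtAlCl2 ionise the benzylic, allylic C2–O bond of the dihydrofuran, and LiAlH4 removes the pivalates in the step that opens the lactone.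
- Assumption: Candida antarctica lipase B shows its usual preference for 1-aryl carbinols (aryl large, vinyl medium) and acylates the (R)-alcohol, so the alcohol left over is (S).
- Locants: the oxolane of 8 and 16 is numbered O1, C2 (aryl), C3, C4, C5. Bicycles 13 and 14 are numbered C1 (bridgehead next to C2 and the carbonyl), C2 (aryl), O3, C4, C5 (bridgehead), C6 (aryl), C7 (C=O).

**Route**

Step 1
Reactants: 1 vanillin
Product: 2 4-formyl-2-methoxyphenyl pivalate
Conditions: PivCl, Et3N, DMAP (cat.), CH2Cl2, 0 °C to rt
Reagents that add atoms: pivaloyl chloride, CC(C)(C)C(Cl)=O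
Why: DMAP-catalysed O-acylation of the phenol should give the hindered aryl ester, which is meant to survive every step up to the final hydride reduction.

Step 2
Reactants: 2 4-formyl-2-methoxyphenyl pivalate; 3 vinylmagnesium bromide
Product: 4 rac-4-(1-hydroxyprop-2-en-1-yl)-2-methoxyphenyl pivalate
Conditions: 3 (1.05 equiv), THF, −78 °C; aq NH4Cl at −78 °C
Reagents that add atoms: vinylmagnesium bromide, C=C[Mg]Br
Why: Grignard 1,2-addition to the aldehyde should be far faster at −78 °C than attack on the tert-butyl-shielded aryl ester, giving the racemic vinyl carbinol.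

Step 3
Reactants: 4 rac-4-(1-hydroxyprop-2-en-1-yl)-2-methoxyphenyl pivalate
Product: 5 (S)-4-(1-hydroxyprop-2-en-1-yl)-2-methoxyphenyl pivalate
Conditions: Novozym 435 (immobilised Candida antarctica lipase B), vinyl acetate, MTBE, 30 °C, stopped just past half conversion; chromatography
Reagents that add atoms: none
Why: Lipase-catalysed kinetic resolution by irreversible transesterification should acetylate the (R)-alcohol (Kazlauskas rule) and leave the (S)-alcohol, whose carbinol centre becomes C2 of the oxolane.

Step 4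
Reactants: 5 (S)-4-(1-hydroxyprop-2-en-1-yl)-2-methoxyphenyl pivalate; 6 allyl bromide
Product: 7 (S)-4-[1-(allyloxy)prop-2-en-1-yl]-2-methoxyphenyl pivalate
Conditions: Ag2O, 6 (5 equiv), 4 Å molecular sieves, Et2O, rt, dark
Reagents that add atoms: allyl bromide, C=CCBr
Why: Silver-oxide-mediated Williamson etherification alkylates the hydroxyl without generating a free alkoxide (which could transfer the aryl pivaloyl group) and breaks no bond at the stereocentre, so the configuration is kept.

Step 5
Reactants: 7 (S)-4-[1-(allyloxy)prop-2-en-1-yl]-2-methoxyphenyl pivalate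
Product: 8 (S)-4-(2,5-dihydrofuran-2-yl)-2-methoxyphenyl pivalate
Conditions: second-generation Grubbs catalyst RuCl2(=CHPh)(H2IMes)(PCy3) (2 mol %), 1,4-benzoquinone (10 mol %), CH2Cl2, 40 °C
Reagents that add atoms: none
Why: Ring-closing metathesis of the two terminal alkenes should close the five-membered ring with loss of ethylene, benzoquinone suppressing hydride-mediated alkene migration, and the stereocentre is untouched.

Step 6
Reactants: 9 homovanillic acid
Product: 10 2-[3-methoxy-4-(pivaloyloxy)phenyl]acetic acid
Conditions: NaOH (aq, 2.2 equiv), PivCl (1.2 equiv), THF–H2O, 0 °C; then HCl to pH 2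
Reagents that add atoms: pivaloyl chloride, CC(C)(C)C(Cl)=O
Why: Schotten–Baumann acylation should take place at the phenoxide of the dianion, any mixed anhydride at the carboxylate being hydrolysed in the aqueous base.

Step 7
Reactants: 10 2-[3-methoxy-4-(pivaloyloxy)phenyl]acetic acid
Product: 11 2-[3-methoxy-4-(pivaloyloxy)phenyl]acetyl chloride
Conditions: (COCl)2, DMF (cat.), CH2Cl2, 0 °C to rt; evaporated and used crude
Reagents that add atoms: oxalyl chloride, O=C(Cl)C(Cl)=O
Why: Vilsmeier-type activation converts the acid into the acid chloride under conditions that leave the aryl pivalate alone.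

Step 8
Reactants: 8 (S)-4-(2,5-dihydrofuran-2-yl)-2-methoxyphenyl pivalate; 11 2-[3-methoxy-4-(pivaloyloxy)phenyl]acetyl chloride
Product: 14 (1S,2S,5R,6S)-2,6-bis[3-methoxy-4-(pivaloyloxy)phenyl]-3-oxabicyclo[3.2.0]heptan-7-one (cis-fused; C6 aryl exo; C2 aryl trans to the cyclobutanone), via arylketene 12 (not isolated), via C6-endo cyclobutanone 13 (not isolated)
Conditions: 11 (2 equiv), Et3N, CH2Cl2, −78 °C; EtAlCl2 (hexanes, 5 equiv), −78 °C; Et3N, aq potassium sodium tartrate; then DBU (0.2 equiv), CH2Cl2, 0 °C on the crude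
Reagents that add atoms: none
Why: Et3N dehydrochlorinates 11 to the aldoketene 12, whose oxygen binds EtAlCl2, and the C3=C4 alkene of 8 attacks the activated central carbon in a concerted but strongly asynchronous [π2s+π2a] event, the Lewis acid promoted ketene–alkene (2+2) cycloaddition known for unactivated cycloalkenes, with C3–C(=O) forming ahead of C4–CH(Ar). The four-membered ring closes when the aluminium enolate carbon collapses onto the developing C4 cation on the same alkene face, so it can only be cis-fused to the oxolane. Both bonds form on the face anti to the C2 aryl, which sets C1 and C5 relative to the resolved C2 centre and hence their absolute configuration. C6 is the only epimerisable centre (benzylic and α to the strained ketone, whereas C1 cannot invert without a trans ring fusion), so catalytic DBU should converge any endo epimer 13 on the exo-aryl isomer 14. The step needs the carbonyl carbon at C3 and the aryl-bearing carbon at C4, a bias that is expected to be modest: the compact sp carbon is the one that can sit next to the substituted C2, the developing positive charge is better placed at C4 (next to a CH2) than at C3 (next to the aryl- and oxygen-bearing C2), and the bulkier CH(Ar) terminus ends on the open C4 side. The extra EtAlCl2 allows for binding to the two pivalate carbonyls, which further deactivates the aryl rings toward ionisation of the C2–O bond.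

Step 9
Reactants: 14 (1S,2S,5R,6S)-2,6-bis[3-methoxy-4-(pivaloyloxy)phenyl]-3-oxabicyclo[3.2.0]heptan-7-one
Product: 15 (3S,3aR,6S,6aS)-3,6-bis[3-methoxy-4-(pivaloyloxy)phenyl]tetrahydro-1H,3H-furo[3,4-c]furan-1-one (cis-fused; C3 aryl exo)
Conditions: mCPBA, NaHCO3, CH2Cl2, 0 °C to rt
Reagents that add atoms: mCPBA, OOC(=O)c1cccc(Cl)c1
Why: Baeyer–Villiger oxidation driven by cyclobutanone strain, in which benzylic C6 should migrate in preference to bridgehead C1 (deactivated by the ring oxygen on the adjacent C2) and does so with retention, turning the exo C6 centre into the (S)-configured lactone carbinol carbon.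

Step 10
Reactants: 15 (3S,3aR,6S,6aS)-3,6-bis[3-methoxy-4-(pivaloyloxy)phenyl]tetrahydro-1H,3H-furo[3,4-c]furan-1-one
Product: 16 (S)-(4-hydroxy-3-methoxyphenyl)[(3R,4R,5S)-4-(hydroxymethyl)-5-(4-hydroxy-3-methoxyphenyl)oxolan-3-yl]methanol
Conditions: LiAlH4 (excess), THF, 0 °C to rt; EtOAc, then aq potassium sodium tartrate at about pH 7
Reagents that add atoms: none
Why: Hydride reduction opens the lactone to the primary alcohol on C3 and the secondary benzylic alcohol on C4 and cleaves both aryl pivalates in the same operation, no stereocentre being touched, and the neutral work-up avoids acid-promoted recyclisation of the p-hydroxybenzylic alcohol.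

**Compound list**

1 | vanillin | COc1cc(C=O)ccc1O | starting material
2 | 4-formyl-2-methoxyphenyl pivalate | COc1cc(C=O)ccc1OC(=O)C(C)(C)C | intermediate
3 | vinylmagnesium bromide | C=C[Mg]Br | starting material
4 | rac-4-(1-hydroxyprop-2-en-1-yl)-2-methoxyphenyl pivalate | C=CC(O)c1ccc(OC(=O)C(C)(C)C)c(OC)c1 | intermediate
5 | (S)-4-(1-hydroxyprop-2-en-1-yl)-2-methoxyphenyl pivalate | C=C[C@H](O)c1ccc(OC(=O)C(C)(C)C)c(OC)c1 | intermediate
6 | allyl bromide | C=CCBr | starting material
7 | (S)-4-[1-(allyloxy)prop-2-en-1-yl]-2-methoxyphenyl pivalate | C=CCO[C@@H](C=C)c1ccc(OC(=O)C(C)(C)C)c(OC)c1 | intermediate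
8 | (S)-4-(2,5-dihydrofuran-2-yl)-2-methoxyphenyl pivalate | C1=CCO[C@@H]1c2ccc(OC(=O)C(C)(C)C)c(OC)c2 | intermediate
9 | homovanillic acid | COc1cc(CC(O)=O)ccc1O | starting material
10 | 2-[3-methoxy-4-(pivaloyloxy)phenyl]acetic acid | COc1cc(CC(O)=O)ccc1OC(=O)C(C)(C)C | intermediate
11 | 2-[3-methoxy-4-(pivaloyloxy)phenyl]acetyl chloride | COc1cc(CC(Cl)=O)ccc1OC(=O)C(C)(C)C | intermediate
12 | [3-methoxy-4-(pivaloyloxy)phenyl]ketene (not isolated) | O=C=Cc1ccc(OC(=O)C(C)(C)C)c(OC)c1 | intermediate
13 | (1S,2S,5R,6R)-2,6-bis[3-methoxy-4-(pivaloyloxy)phenyl]-3-oxabicyclo[3.2.0]heptan-7-one, C6 aryl endo (not isolated) | O=C1[C@@H](c3ccc(OC(=O)C(C)(C)C)c(OC)c3)[C@H]2CO[C@H](c4ccc(OC(=O)C(C)(C)C)c(OC)c4)[C@@H]12 | intermediate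
14 | (1S,2S,5R,6S)-2,6-bis[3-methoxy-4-(pivaloyloxy)phenyl]-3-oxabicyclo[3.2.0]heptan-7-one, C6 aryl exo | O=C1[C@H](c3ccc(OC(=O)C(C)(C)C)c(OC)c3)[C@H]2CO[C@H](c4ccc(OC(=O)C(C)(C)C)c(OC)c4)[C@@H]12 | intermediate
15 | (3S,3aR,6S,6aS)-3,6-bis[3-methoxy-4-(pivaloyloxy)phenyl]tetrahydro-1H,3H-furo[3,4-c]furan-1-one | O=C1O[C@H](c3ccc(OC(=O)C(C)(C)C)c(OC)c3)[C@H]2CO[C@H](c4ccc(OC(=O)C(C)(C)C)c(OC)c4)[C@@H]12 | intermediate
16 | (S)-(4-hydroxy-3-methoxyphenyl)[(3R,4R,5S)-4-(hydroxymethyl)-5-(4-hydroxy-3-methoxyphenyl)oxolan-3-yl]methanol | COc1cc([C@@H](O)[C@H]2CO[C@H](c3ccc(O)c(OC)c3)[C@H]2CO)ccc1O | target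

**Step count**

Total: 10 steps. Longest linear sequence: 8 steps (steps 1, 2, 3, 4, 5, 8, 9, 10, from vanillin).

**Steps most likely to fail**

1. Step 8. The ketene may add in the reverse orientation (aryl-bearing carbon to C3). The monosubstituted ketene may also dimerise, or the aluminium Lewis acid may open the benzylic C2–O bond, before cycloaddition occurs. Fallback, setting out from 11 and 8 and coming back at 14: 11 is treated with dimethylamine to give N,N-dimethyl-2-[3-methoxy-4-(pivaloyloxy)phenyl]acetamide F1. Tf2O and 2,4,6-collidine in 1,2-dichloroethane convert F1 into the keteniminium triflate F2, a ketene surrogate that does not dimerise and needs no aluminium reagent. Its thermal (2+2) addition to 8 should give the cyclobutaniminium triflate F3. Aqueous NaHCO3 hydrolysis and the same DBU equilibration return to 14. This removes the dimerisation and Lewis-acid problems; the orientation still rests on the same charge preference for C4.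

2. Step 9. Bridgehead C1 may migrate in competition with benzylic C6, putting the oxygen on the wrong side of the carbonyl; the acyloxy-substituted aryl makes C6 a less eager migrating group. Fallback, setting out from 14 and coming back at 15: TBSOTf and Et3N enolise only toward the benzylic carbon and give the 7-silyloxy-bicyclohept-6-ene silyl enol ether F4. Ozonolysis (O3, CH2Cl2–MeOH, −78 °C; Me2S) cleaves C6=C7 to the (2S,3S,4R)-4-aroyl-2-aryl-oxolane-3-carboxylic acid keto acid F5. TMSCHN2 gives the keto methyl ester F6. Me-CBS oxazaborolidine (of whichever handedness delivers the drawn configuration) with BH3·SMe2 should reduce the aryl ketone under reagent control to the (S)-carbinol hydroxy ester F7, which lactonises (pyridinium p-toluenesulfonate, CH2Cl2) to 15. The oxygen position is then fixed by construction.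

3. Step 4. The silver-mediated etherification may be slow, and during it the benzylic, allylic alcohol may ionise (erosion of enantiopurity, allylic transposition) or a pivaloyl group may migrate. Fallback, setting out from 5 and coming back at 7: O-allylation through a π-allylpalladium electrophile under neutral conditions (allyl tert-butyl carbonate, Pd2(dba)3, 1,4-bis(diphenylphosphino)butane, THF, 60 °C). Only a catalytic, hindered tert-butoxide is generated and no new compound arises on the way (F0).

**Further compounds**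

F1 | step 8 | N,N-dimethyl-2-[3-methoxy-4-(pivaloyloxy)phenyl]acetamide | CN(C)C(=O)Cc1ccc(OC(=O)C(C)(C)C)c(OC)c1
F2 | step 8 | N,N-dimethyl aryl keteniminium triflate | C[N+](C)=C=Cc1ccc(OC(=O)C(C)(C)C)c(OC)c1.[O-]S(=O)(=O)C(F)(F)F
F3 | step 8 | (1R,2S,5R,6S)-2,6-diaryl-3-oxabicyclo[3.2.0]heptan-7-ylidene dimethyliminium triflate | C[N+](C)=C1[C@H](c3ccc(OC(=O)C(C)(C)C)c(OC)c3)[C@H]2CO[C@H](c4ccc(OC(=O)C(C)(C)C)c(OC)c4)[C@@H]12.[O-]S(=O)(=O)C(F)(F)F
F4 | step 9 | (1S,2S,5S)-7-(tert-butyldimethylsilyloxy)-2,6-diaryl-3-oxabicyclo[3.2.0]hept-6-ene | CC(C)(C)[Si](C)(C)OC1=C(c3ccc(OC(=O)C(C)(C)C)c(OC)c3)[C@H]2CO[C@H](c4ccc(OC(=O)C(C)(C)C)c(OC)c4)[C@@H]12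
F5 | step 9 | (2S,3S,4R)-4-[3-methoxy-4-(pivaloyloxy)benzoyl]-2-[3-methoxy-4-(pivaloyloxy)phenyl]oxolane-3-carboxylic acid | O=C(c3ccc(OC(=O)C(C)(C)C)c(OC)c3)[C@H]1CO[C@H](c4ccc(OC(=O)C(C)(C)C)c(OC)c4)[C@H]1C(O)=O
F6 | step 9 | methyl ester of F5 | O=C(c3ccc(OC(=O)C(C)(C)C)c(OC)c3)[C@H]1CO[C@H](c4ccc(OC(=O)C(C)(C)C)c(OC)c4)[C@H]1C(=O)OC
F7 | step 9 | methyl (2S,3S,4R)-4-[(S)-hydroxy(aryl)methyl]-2-aryl-oxolane-3-carboxylate | O[C@H](c3ccc(OC(=O)C(C)(C)C)c(OC)c3)[C@H]1CO[C@H](c4ccc(OC(=O)C(C)(C)C)c(OC)c4)[C@H]1C(=O)OC
F0 | step 4 | none | none
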